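**Retrosynthetic overview**
1. Target 20 ⇐ 19 by removal of the C6 ketal and the C8 silyl ether; 19 ⇐ epoxy alcohol 17 by transannular C11–O–C14 ether formation (the key C–O bond; sets C11 and C14) and O‑acetylation.
2. 17 ⇐ macrocyclic enone 15 by isopropyl addition at C11 and reagent-controlled epoxidation of the (E)-C14=C1 alkene (sets C1 and C14).
3. 15 ⇐ open-chain keto-phosphonate aldehyde 14 by Horner–Wadsworth–Emmons ring closure (C9=C10).
4. 14 ⇐ (S)-citronellic acid (C1–C6, C13, C14; C4 from the chiral pool) + MeLi (C7) + methyl pyruvate (C8, C9; C8 by asymmetric Mukaiyama aldol) + dimethyl (2-oxopropyl)phosphonate (C10–C12).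
5. Ring order: the 14-membered carbocycle first, then the oxolane ring across it.

Assumption: carbons are labelled C1–C14 as the ring atoms in the order of the target SMILES (C1 = CH–OAc, C4 = CHMe, C6 = C=O, C8 = C(OH)Me, C9=C10, C11 = C(iPr)–O, C14 = C(Me)–O); the labels are kept for the open-chain precursors.
Assumption: catalyst senses follow the accepted models (the (R,R)-tBu-box copper catalyst gives the (R)-pyruvate adduct; the D-fructose-derived Shi ketone gives the (R,R)-epoxide from an (E)-trisubstituted alkene); if either proved opposite, the mirror-image catalyst is used.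

**Step 1**
Reactants: 1 (3S)-3,7-dimethyloct-6-enoic acid ((S)-citronellic acid)
Product: 2 (4S)-4,8-dimethylnon-7-en-2-one
Conditions: MeLi (2.2 equiv), Et2O, 0 °C → rt; aq. NH4Cl
Reagents that add atoms: methyllithium, [Li]C
Why: Organolithium addition to the lithium carboxylate stops at the dilithio gem-diolate and gives the methyl ketone on work-up (ketone synthesis from a carboxylic acid); C4 is not touched.

**Step 2**
Reactants: 2 (4S)-4,8-dimethylnon-7-en-2-one
Product: 3 trimethyl{[(4S)-4,8-dimethylnona-1,7-dien-2-yl]oxy}silane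
Conditions: LiN(iPr)2, Me3SiCl (internal quench), THF, −78 °C
Reagents that add atoms: chlorotrimethylsilane, C[Si](C)(C)Cl
Why: Kinetic enolisation at the methyl group (the CH2 side is β-branched) and O-silylation give the terminal silyl enol ether (kinetic silyl enol ether formation).

**Step 3**
Reactants: 3 trimethyl{[(4S)-4,8-dimethylnona-1,7-dien-2-yl]oxy}silane and 4 methyl 2-oxopropanoate (methyl pyruvate)
Product: 6 methyl (2R,6S)-2-hydroxy-2,6,10-trimethyl-4-oxoundec-9-enoate, via trimethylsilyl ether of the aldol adduct 5 (not isolated)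
Conditions: [Cu((R,R)-tBu-box)](OTf)2 (10 mol %), THF, −78 °C; then 1 M HCl, THF
Reagents that add atoms: none
Why: Catalytic enantioselective Mukaiyama aldol addition to a pyruvate ester: the pyruvate chelates divalent copper in a square-planar complex, the tert-butyl groups block one ketone face, and the enolsilane adds to the other to set C8 as (R).

**Step 4**
Reactants: 6 methyl (2R,6S)-2-hydroxy-2,6,10-trimethyl-4-oxoundec-9-enoate
Product: 8 methyl (2R)-3-{2-[(2S)-2,6-dimethylhept-5-en-1-yl]-1,3-dioxolan-2-yl}-2-methyl-2-[(triethylsilyl)oxy]propanoate, via triethylsilyl ether ketone 7 (not isolated)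
Conditions: Et3SiOTf, 2,6-lutidine, CH2Cl2, −78 → 0 °C; then Me3SiOCH2CH2OSiMe3, Me3SiOTf, −78 → −20 °C
Reagents that add atoms: triethylsilyl triflate, CC[Si](CC)(CC)OS(=O)(=O)C(F)(F)F; 1,2-bis(trimethylsilyloxy)ethane, C[Si](C)(C)OCCO[Si](C)(C)C
Why: Silyl triflate silylation of the tertiary alcohol, then aprotic Noyori ketalisation of the C6 ketone in the same flask, masks the aldol unit without the acid and heat that would dehydrate it.

**Step 5**
Reactants: 8 (TES ether, C6 dioxolane, methyl ester)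
Product: 9 methyl (2R)-3-{2-[(2S,5E)-7-hydroxy-2,6-dimethylhept-5-en-1-yl]-1,3-dioxolan-2-yl}-2-methyl-2-[(triethylsilyl)oxy]propanoate
Conditions: SeO2 (0.5 equiv), t-BuOOH, CH2Cl2, rt
Reagents that add atoms: tert-butyl hydroperoxide, CC(C)(C)OO
Why: Selenium dioxide allylic oxidation (ene reaction, then [2,3]-shift) hydroxylates the (E)-methyl group of the trisubstituted alkene, giving the (E)-allylic alcohol at C13 and fixing the (E)-C14=C1 geometry.

**Step 6**
Reactants: 9 (C13 allylic alcohol)
Product: 10 methyl (2R)-3-{2-[(2S,5E)-7-bromo-2,6-dimethylhept-5-en-1-yl]-1,3-dioxolan-2-yl}-2-methyl-2-[(triethylsilyl)oxy]propanoate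
Conditions: CBr4, PPh3, CH2Cl2, 0 °C
Reagents that add atoms: carbon tetrabromide, BrC(Br)(Br)Br
Why: Appel bromination of the only free (primary allylic) alcohol under neutral conditions, with the alkene geometry retained.

**Step 7**
Reactants: 10 (C13 allylic bromide) and 11 dimethyl (2-oxopropyl)phosphonate
Product: 12 methyl (2R)-3-{2-[(2S,5E)-10-(dimethoxyphosphoryl)-2,6-dimethyl-9-oxodec-5-en-1-yl]-1,3-dioxolan-2-yl}-2-methyl-2-[(triethylsilyl)oxy]propanoate
Conditions: 11, NaH then n-BuLi, THF, 0 °C; then 10, −78 → 0 °C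
Reagents that add atoms: none
Why: γ-Alkylation of the β-ketophosphonate dianion by the allylic bromide (SN2 at C13) forms C12–C13; the tertiary α-silyloxy ester is too hindered to compete at this temperature.

**Step 8**
Reactants: 12 (β-ketophosphonate methyl ester)
Product: 13 dimethyl {(5E,9S)-2-hydroxy-10-[2-((2R)-3-hydroxy-2-methyl-2-[(triethylsilyl)oxy]propyl)-1,3-dioxolan-2-yl]-5,9-dimethyldec-5-en-1-yl}phosphonate (both C11 epimers)
Conditions: iBu2AlH (6 equiv), CH2Cl2, −78 → 0 °C; Rochelle salt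
Reagents that add atoms: none
Why: Hydride reduction takes the ester to the primary alcohol and the ketone to the carbinol, so that the next oxidation delivers aldehyde and ketophosphonate together; the new C11 carbinol centre is removed again in step 9.

**Step 9**
Reactants: 13 (diol phosphonate)
Product: 14 (2R)-3-{2-[(2S,5E)-10-(dimethoxyphosphoryl)-2,6-dimethyl-9-oxodec-5-en-1-yl]-1,3-dioxolan-2-yl}-2-methyl-2-[(triethylsilyl)oxy]propanal
Conditions: Dess–Martin periodinane (3 equiv), pyridine, CH2Cl2, rt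
Reagents that add atoms: none
Why: Dess–Martin oxidation converts the primary alcohol into the non-enolisable C9 aldehyde and the β-hydroxyphosphonate into the β-ketophosphonate under neutral conditions.

**Step 10**
Reactants: 14 (keto-phosphonate aldehyde)
Product: 15 (7R,8E,13E,17S)-7,13,17-trimethyl-7-[(triethylsilyl)oxy]-1,4-dioxaspiro[4.13]octadeca-8,13-dien-10-one
Conditions: LiCl, iPr2NEt, MeCN, rt → 40 °C, 1 mM (slow addition)
Reagents that add atoms: none
Why: Intramolecular Horner–Wadsworth–Emmons olefination under Masamune–Roush conditions closes the 14-membered ring and gives the (E)-C9=C10 enone.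

**Step 11**
Reactants: 15 (macrocyclic enone)
Product: 16 (7R,8E,13E,17S)-7,13,17-trimethyl-10-(propan-2-yl)-7-[(triethylsilyl)oxy]-1,4-dioxaspiro[4.13]octadeca-8,13-dien-10-ol (both C11 epimers; C10 in this name)
Conditions: iPrLi, CeCl3, THF, −78 °C
Reagents that add atoms: isopropyllithium, CC(C)[Li]
Why: Organocerium 1,2-addition to the enone, without enolisation or conjugate addition, gives the tertiary allylic alcohol; its configuration need not be controlled because step 13 is stereoconvergent.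

**Step 12**
Reactants: 16 (tertiary allylic alcohol, C11 epimers)
Product: 17 (13R,14R)-13,14-epoxide of 16 (locants of 16; C14 and C1 of the target labels; both C11 epimers)
Conditions: D-fructose-derived Shi ketone (0.3 equiv), Oxone (2KHSO5·KHSO4·K2SO4), K2CO3, Bu4NHSO4, MeCN/CH2(OMe)2/aq. Na2B4O7 buffer (pH 10.5), 0 °C
Reagents that add atoms: potassium peroxymonosulfate (KHSO5, active part of Oxone), [K+].[O-]S(=O)(=O)OO
Why: Shi asymmetric epoxidation (chiral dioxirane, spiro transition state) selects the electron-rich trisubstituted C14=C1 alkene over the shielded C9=C10 alkene and gives the (14R,1R)-epoxide under reagent control, which sets C1.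

**Step 13**
Reactants: 17 (epoxy alcohol, C11 epimers)
Product: 19 C1 acetate of the oxolane-bridged macrocycle: (1R,4S,8R,9E,11S,14S), C11–O–C14 ether bridge, C6 ethylene ketal, C8–OSiEt3, via oxolane-bridged C1 alcohol 18 (not isolated)
Conditions: Re2O7 (5 mol %), CH2Cl2, 0 °C → rt; then pyridine, Ac2O, DMAP, rt
Reagents that add atoms: acetic anhydride, CC(=O)OC(C)=O
Why: Proposed new method: a stereoconvergent transannular epoxide-opening etherification. The tertiary allylic C11–OH forms a perrhenate ester, and both C11 epimers interconvert through the C9–C11 allyl cation and 1,3-transposition manifold. The perrhenic acid formed activates the epoxide, and only the (11S)-alcohol can reach the rear face of C14 across the ring. That attack is 5-exo and Markovnikov, inverts C14 to (S), and leaves the epoxide oxygen on C1. It gives the cis-bridged oxolane. A trans-bridged ether would be a strained tertiary allylic ether that re-ionises and drains to the same product. The C8 oxygen is kept out of the manifold as its silyl ether. The closest known reactions are the Re2O7-catalysed 1,3-transposition of allylic alcohols, its use with epoxide trapping to make cyclic ethers in open-chain systems, and the acid-catalysed hydroxy-epoxide cyclisation. Ac2O/DMAP then esterifies the only free alcohol, the secondary C1–OH.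

**Step 14**
Reactants: 19 (protected target)
Product: 20 (1S,2R,5S,9R,10E,12S)-9-hydroxy-1,5,9-trimethyl-7-oxo-12-(propan-2-yl)-15-oxabicyclo[10.2.1]pentadec-10-en-2-yl acetate (target)
Conditions: PPTS, acetone/H2O (10:1), 50 °C
Reagents that add atoms: water, O
Why: Mild acid hydrolysis removes the dioxolane and the tertiary triethylsilyl ether without ionising the tertiary allylic alcohol or the allylic ether, and leaves the acetate in place.

**Compound list**
1 | (3S)-3,7-dimethyloct-6-enoic acid ((S)-citronellic acid) | CC(C)=CCC[C@H](C)CC(=O)O | starting material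
2 | (4S)-4,8-dimethylnon-7-en-2-one | CC(C)=CCC[C@H](C)CC(C)=O | intermediate
3 | trimethyl{[(4S)-4,8-dimethylnona-1,7-dien-2-yl]oxy}silane | CC(C)=CCC[C@H](C)CC(=C)O[Si](C)(C)C | intermediate
4 | methyl 2-oxopropanoate (methyl pyruvate) | CC(=O)C(=O)OC | starting material
5 | methyl (2R,6S)-2,6,10-trimethyl-4-oxo-2-[(trimethylsilyl)oxy]undec-9-enoate | CC(C)=CCC[C@H](C)CC(=O)C[C@@](C)(O[Si](C)(C)C)C(=O)OC | intermediate (not isolated)
6 | methyl (2R,6S)-2-hydroxy-2,6,10-trimethyl-4-oxoundec-9-enoate | CC(C)=CCC[C@H](C)CC(=O)C[C@@](C)(O)C(=O)OC | intermediate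
7 | methyl (2R,6S)-2,6,10-trimethyl-4-oxo-2-[(triethylsilyl)oxy]undec-9-enoate | CC(C)=CCC[C@H](C)CC(=O)C[C@@](C)(O[Si](CC)(CC)CC)C(=O)OC | intermediate (not isolated)
8 | methyl (2R)-3-{2-[(2S)-2,6-dimethylhept-5-en-1-yl]-1,3-dioxolan-2-yl}-2-methyl-2-[(triethylsilyl)oxy]propanoate | CC(C)=CCC[C@H](C)CC1(OCCO1)C[C@@](C)(O[Si](CC)(CC)CC)C(=O)OC | intermediate
9 | methyl (2R)-3-{2-[(2S,5E)-7-hydroxy-2,6-dimethylhept-5-en-1-yl]-1,3-dioxolan-2-yl}-2-methyl-2-[(triethylsilyl)oxy]propanoate | OC/C(C)=C/CC[C@H](C)CC1(OCCO1)C[C@@](C)(O[Si](CC)(CC)CC)C(=O)OC | intermediate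
10 | methyl (2R)-3-{2-[(2S,5E)-7-bromo-2,6-dimethylhept-5-en-1-yl]-1,3-dioxolan-2-yl}-2-methyl-2-[(triethylsilyl)oxy]propanoate | BrC/C(C)=C/CC[C@H](C)CC1(OCCO1)C[C@@](C)(O[Si](CC)(CC)CC)C(=O)OC | intermediate
11 | dimethyl (2-oxopropyl)phosphonate | CC(=O)CP(=O)(OC)OC | starting material
12 | methyl (2R)-3-{2-[(2S,5E)-10-(dimethoxyphosphoryl)-2,6-dimethyl-9-oxodec-5-en-1-yl]-1,3-dioxolan-2-yl}-2-methyl-2-[(triethylsilyl)oxy]propanoate | COP(=O)(OC)CC(=O)CC/C(C)=C/CC[C@H](C)CC1(OCCO1)C[C@@](C)(O[Si](CC)(CC)CC)C(=O)OC | intermediate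
13 | dimethyl {(5E,9S)-2-hydroxy-10-[2-((2R)-3-hydroxy-2-methyl-2-[(triethylsilyl)oxy]propyl)-1,3-dioxolan-2-yl]-5,9-dimethyldec-5-en-1-yl}phosphonate, both C11 epimers | COP(=O)(OC)CC(O)CC/C(C)=C/CC[C@H](C)CC1(OCCO1)C[C@@](C)(O[Si](CC)(CC)CC)CO | intermediate
14 | (2R)-3-{2-[(2S,5E)-10-(dimethoxyphosphoryl)-2,6-dimethyl-9-oxodec-5-en-1-yl]-1,3-dioxolan-2-yl}-2-methyl-2-[(triethylsilyl)oxy]propanal | COP(=O)(OC)CC(=O)CC/C(C)=C/CC[C@H](C)CC1(OCCO1)C[C@@](C)(O[Si](CC)(CC)CC)C=O | intermediate
15 | (7R,8E,13E,17S)-7,13,17-trimethyl-7-[(triethylsilyl)oxy]-1,4-dioxaspiro[4.13]octadeca-8,13-dien-10-one | O=C1/C=C/[C@](C)(O[Si](CC)(CC)CC)CC2(OCCO2)C[C@@H](C)CC/C=C(\C)/CC1 | intermediate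
16 | (7R,8E,13E,17S)-7,13,17-trimethyl-10-(propan-2-yl)-7-[(triethylsilyl)oxy]-1,4-dioxaspiro[4.13]octadeca-8,13-dien-10-ol, both C11 epimers | CC(C)C1(O)/C=C/[C@](C)(O[Si](CC)(CC)CC)CC2(OCCO2)C[C@@H](C)CC/C=C(\C)/CC1 | intermediate
17 | (13R,14R)-13,14-epoxide of 16 (locants of 16), both C11 epimers | CC(C)C1(O)/C=C/[C@](C)(O[Si](CC)(CC)CC)CC2(OCCO2)C[C@@H](C)CC[C@H]3O[C@]3(C)CC1 | intermediate
18 | oxolane-bridged alcohol (1R,4S,8R,9E,11S,14S): C11–O–C14 ether bridge, C1–OH, C6 ethylene ketal, C8–OSiEt3 | O[C@@H]1CC[C@H](C)CC3(OCCO3)C[C@@](C)(O[Si](CC)(CC)CC)/C=C/[C@@]2(C(C)C)CC[C@]1(C)O2 | intermediate (not isolated)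
19 | C1 acetate of 18 | CC(=O)O[C@@H]1CC[C@H](C)CC3(OCCO3)C[C@@](C)(O[Si](CC)(CC)CC)/C=C/[C@@]2(C(C)C)CC[C@]1(C)O2 | intermediate
20 | (1S,2R,5S,9R,10E,12S)-9-hydroxy-1,5,9-trimethyl-7-oxo-12-(propan-2-yl)-15-oxabicyclo[10.2.1]pentadec-10-en-2-yl acetate | CC(=O)O[C@@H]1CC[C@H](C)CC(=O)C[C@@](C)(O)/C=C/[C@@]2(C(C)C)CC[C@]1(C)O2 | target

**Step count and risks**
Total steps: 14. Longest linear sequence: 14 (from 1).

Most likely to fail:

Step 13 (the proposed new step). The risks are dehydration of the tertiary allylic alcohol to a diene, non-productive epoxide opening, or loss of the C8 silyl ether under the rhenium catalyst. The fallback sets out from 17 and comes back at 18. The two C11 epimers of 17 are separated on silica. The matched (11S)-epoxy alcohol F1 is cyclised with camphorsulfonic acid (5 mol %) in CH2Cl2 at 0 °C. This is the classical acid-catalysed 5-exo hydroxy-epoxide opening with inversion at C14, and it gives 18. 18 is then acetylated with Ac2O, pyridine and DMAP to 19 as in step 13. This is known chemistry, with the yield capped by the share of the (11S) epimer; the (11R) epimer is set aside.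

Step 10 (macrocyclic olefination at a hindered, α-quaternary aldehyde). The fallback closes the ring at C12–C13 instead; it sets out from 9 and comes back at 15. 9 is half-reduced with iBu2AlH (2.2 equiv, CH2Cl2, −78 °C) to the hydroxy aldehyde F3. Intermolecular Horner–Wadsworth–Emmons reaction with the dianion of methyl 4-(dimethoxyphosphoryl)-3-oxobutanoate (NaH then n-BuLi, THF, 0 °C) gives the (E)-enone β-keto ester F4. ClCO2Me and pyridine convert its allylic alcohol into the methyl carbonate F5. Pd(PPh3)4 (zerovalent palladium, 10 mol %) in THF at 60 °C and 2 mM closes the ring by intramolecular Tsuji–Trost alkylation at the primary allyl terminus, giving the 14-membered β-keto ester F6. Krapcho demethoxycarbonylation (LiCl, wet DMSO, 120 °C) gives 15.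

Step 5 (moderate yield, over-oxidation to the enal, minor regioisomers). The fallback sets out from 8 and comes back at 9. Cross-metathesis of 8 with methacrolein (second-generation Hoveyda–Grubbs catalyst, CH2Cl2, 40 °C) gives the (E)-enal F2 with loss of 2-methylpropene. Luche reduction (NaBH4, CeCl3·7H2O, MeOH, 0 °C) gives 9.

**Further compounds**
F1 | step 13 | (11S)-epimer of epoxy alcohol 17 (C10 S in the locants of 16) | CC(C)[C@]1(O)/C=C/[C@](C)(O[Si](CC)(CC)CC)CC2(OCCO2)C[C@@H](C)CC[C@H]3O[C@]3(C)CC1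
F2 | step 5 | methyl (2R)-3-{2-[(2S,5E)-2,6-dimethyl-7-oxohept-5-en-1-yl]-1,3-dioxolan-2-yl}-2-methyl-2-[(triethylsilyl)oxy]propanoate | O=C/C(C)=C/CC[C@H](C)CC1(OCCO1)C[C@@](C)(O[Si](CC)(CC)CC)C(=O)OC
F3 | step 10 | (2R)-3-{2-[(2S,5E)-7-hydroxy-2,6-dimethylhept-5-en-1-yl]-1,3-dioxolan-2-yl}-2-methyl-2-[(triethylsilyl)oxy]propanal | OC/C(C)=C/CC[C@H](C)CC1(OCCO1)C[C@@](C)(O[Si](CC)(CC)CC)C=O
F4 | step 10 | methyl (4E,6R)-7-{2-[(2S,5E)-7-hydroxy-2,6-dimethylhept-5-en-1-yl]-1,3-dioxolan-2-yl}-6-methyl-3-oxo-6-[(triethylsilyl)oxy]hept-4-enoate | OC/C(C)=C/CC[C@H](C)CC1(OCCO1)C[C@@](C)(O[Si](CC)(CC)CC)/C=C/C(=O)CC(=O)OC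
F5 | step 10 | C13 methyl carbonate of F4 | COC(=O)OC/C(C)=C/CC[C@H](C)CC1(OCCO1)C[C@@](C)(O[Si](CC)(CC)CC)/C=C/C(=O)CC(=O)OC
F6 | step 10 | methyl (7R,8E,13E,17S)-7,13,17-trimethyl-10-oxo-7-[(triethylsilyl)oxy]-1,4-dioxaspiro[4.13]octadeca-8,13-diene-11-carboxylate, both C11 epimers of this name | COC(=O)C1C/C(C)=C/CC[C@H](C)CC2(OCCO2)C[C@@](C)(O[Si](CC)(CC)CC)/C=C/C1=O
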